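## Retrosynthetic overview

- Target 16 comes from syn-elimination of an axial C7 selenoxide, which can reach only H-6. The selenide is the PhSeH adduct of the Δ7-17-enal, the enal comes from a ¹O₂ ene/dehydration of the Δ8(17) olefin, and the olefin comes from the 8-ol.
- Side chain: C13=C14 is made by a Wittig reaction on a 16-hydroxy-13-ketone. The key bond C13–C16 is made by adding a hydroxymethyl anion (LiCH2OLi) to the lactone carbonyl of ent-ambreinolide.
- ent-Ambreinolide comes from one catalytic asymmetric polyene cyclisation of farnesylacetic acid. Ring A closes first, then ring B, then the δ-lactone.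
- Farnesylacetic acid comes from farnesyl bromide and the acetic acid dianion.

Assumption: labdane numbering is used throughout; (2E,6E)-farnesyl bromide, Bu3SnCH2OH and Ph3P=CHCO2t-Bu are bought as catalogue chemicals, and the IDPi acid is accessible in either enantiomeric form from (R)- or (S)-BINOL.

## Route

Step 1
Reactants: 1 (2E,6E)-farnesyl bromide
Product: 2 (4E,8E)-farnesylacetic acid
Conditions: AcOH, LDA (2.1 equiv), THF–DMPU, 0 → 40 °C; then 1, 0 °C → rt; 1 M HCl
Reagents that add atoms: acetic acid, CC(=O)O
Why: SN2 alkylation of the acetic acid dianion (carboxylate-enolate alkylation) at the primary allylic bromide adds C12 and C13 in one operation, leaves both E-olefins untouched and forms no stereocentre.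

Step 2
Reactants: 2 (4E,8E)-farnesylacetic acid
Product: 3 ent-ambreinolide
Conditions: confined imidodiphosphorimidate (IDPi) Brønsted acid (3 mol %, the antipode of the catalyst that gives the natural series), (CF3)3COH, 0 °C; recrystallise
Reagents that add atoms: none
Why: In this proton-initiated biomimetic polyene cyclisation terminated by the carboxyl group, Stork–Eschenmoser anti additions through the chair–chair fold of the all-E triene set the relative configuration (H-5/CH3-20 trans, H-9 anti to CH3-20, 8-O equatorial), and the chiral counter-anion selects the face of the terminal olefin that is protonated, so the catalyst antipode gives the ent series; the racemic lactonisation of 2 is classical and the asymmetric version is known for the lower homologue acid.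

Step 3
Reactants: 3 ent-ambreinolide
Product: 5 ent-8α,16-dihydroxy-14,15-dinorlabdan-13-one, via dilithium hemiketal adduct 4 (not isolated)
Conditions: Bu3SnCH2OH (1.3 equiv), n-BuLi (2.6 equiv), THF, −78 → −30 °C; then 3, −78 °C; AcOH quench at −78 °C
Reagents that add atoms: (tributylstannyl)methanol, CCCC[Sn](CCCC)(CCCC)CO
Why: Proposed new method: C,O-dilithiated methanol, a hydroxymethyl anion whose oxygen-bearing carbon has reversed polarity, adds once to the unhindered lactone carbonyl C13 (nucleophilic acyl addition joining two naturally electrophilic carbons), and the Li-chelated tetrahedral adduct 4 holds at −78 °C until the acid quench, so no second addition occurs and C8–O is released as the free tertiary alcohol without any protecting group; the closest known reactions are mono-additions of MOMOCH2Li or BnOCH2Li to lactones and additions of LiCH2OLi to ketones, and no stereocentre is touched.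

Step 4
Reactants: 5 ent-8α,16-dihydroxy-14,15-dinorlabdan-13-one
Product: 6 tert-butyl ent-8α,16-dihydroxylabd-13E-en-15-oate
Conditions: Ph3P=CHCO2t-Bu (2 equiv), toluene, 90 °C
Reagents that add atoms: tert-butyl (triphenylphosphoranylidene)acetate, CC(C)(C)OC(=O)C=P(c1ccccc1)(c1ccccc1)c1ccccc1
Why: In this Wittig olefination with a stabilised ylide, the α-hydroxy ketone is activated towards the ylide and, as with hydroxyacetone, places the oxygenated CH2 group anti to the ester, which sets the 13E geometry (CH2OH trans to the ester, C12 chain cis to it); the minor Z isomer is removed by chromatography.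

Step 5
Reactants: 6 tert-butyl ent-8α,16-dihydroxylabd-13E-en-15-oate
Product: 9 tert-butyl ent-16-acetoxylabda-8(17),13E-dien-15-oate, via hydroxy acetate 7 (not isolated), via chlorosulfite 8 (not isolated)
Conditions: Ac2O (1.1 equiv), pyridine, DMAP (cat.), CH2Cl2, 0 °C; then SOCl2 (2 equiv), −78 → −30 °C
Reagents that add atoms: acetic anhydride, CC(=O)OC(C)=O
Why: Chemoselective acetylation of the primary allylic alcohol is followed in the same pot by SOCl2–pyridine dehydration (E2 of the chlorosulfite), and because the equatorial C8–O bond has no anti-periplanar ring hydrogen, only a hydrogen of the freely rotating C17 methyl can leave, so the exocyclic Δ8(17) olefin is the main product and C9 is untouched.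

Step 6
Reactants: 9 tert-butyl ent-16-acetoxylabda-8(17),13E-dien-15-oate
Product: 12 tert-butyl ent-16-acetoxy-17-oxolabda-7,13E-dien-15-oate, via allylic hydroperoxide 10 (not isolated), via allylic peracetate 11 (not isolated)
Conditions: O2, TPP (cat.), white LED, Ac2O, pyridine, DMAP (cat.), CH2Cl2, 0 °C
Reagents that add atoms: dioxygen, O=O
Why: In this Schenck ene reaction followed by Kornblum–DeLaMare-type fragmentation of the peracetate, ¹O₂ attacks only the electron-rich 1,1-disubstituted olefin (the enoate is inert) from the face away from CH3-20 and takes axial H-7 rather than H-9 (whose loss would push C11 and C17 into A1,3 strain), so the double bond moves to C7=C8 and C17 reaches the aldehyde level in one pot.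

Step 7
Reactants: 12 tert-butyl ent-16-acetoxy-17-oxolabda-7,13E-dien-15-oate
Product: 14 ent-16-acetoxy-17-oxo-7α-(phenylselanyl)-8βH-labd-13E-en-15-oic acid, via enal acid 13 (not isolated)
Conditions: TFA–CH2Cl2 (1:4), 0 °C → rt, evaporate with toluene; then PhSeH (1.2 equiv), Et3N (10 mol %), CH2Cl2, −40 °C
Reagents that add atoms: benzeneselenol, [SeH]c1ccccc1
Why: After acidolysis of the tert-butyl ester (E1), the seleno-Michael addition delivers PhSe axially to C7 on the face opposite CH3-20 and the enol is protonated anti to it, giving the axial selenide and the equatorial 8-CHO (H-8 syn to CH3-20, CHO trans to the C9 chain), which is also the more stable C8 epimer, so C8 is set under both kinetic and thermodynamic control.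

Step 8
Reactants: 14 ent-16-acetoxy-17-oxo-7α-(phenylselanyl)-8βH-labd-13E-en-15-oic acid
Product: 16 target CNP0217581.1, via selenoxide 15 (not isolated)
Conditions: NaIO4 (1.5 equiv), THF–pH 7 phosphate buffer, 0 °C → rt; work-up at pH 4
Reagents that add atoms: none
Why: In this selenoxide syn-elimination the axial selenoxide has a cis hydrogen only at C6 (H-8 is trans-diaxial to Se and out of reach), so the olefin must form at C6=C7, away from the carbonyl, and the cold near-neutral medium suppresses E1cB loss and conjugation, so the C8 centre from step 7 is kept.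

## Compound list

1 | (2E,6E)-farnesyl bromide, (2E,6E)-1-bromo-3,7,11-trimethyldodeca-2,6,10-triene | CC(C)=CCC/C(C)=C/CC/C(C)=C/CBr | starting material
2 | (4E,8E)-farnesylacetic acid, (4E,8E)-5,9,13-trimethyltetradeca-4,8,12-trienoic acid | CC(C)=CCC/C(C)=C/CC/C(C)=C/CCC(=O)O | intermediate
3 | ent-ambreinolide, ent-14,15,16-trinorlabdan-13,8-olide, (5R,8S,9S,10R); trans-anti-trans tricycle, O on C8 equatorial, CH3-17 axial and syn to CH3-20 | O=C1CC[C@@H]2[C@@](C)(O1)CC[C@@H]3C(C)(C)CCC[C@@]23C | intermediate
4 | dilithium hemiketal adduct of 3 with LiCH2OLi (C13 configuration undefined) | [Li]OCC1(O[Li])CC[C@@H]2[C@@](C)(O1)CC[C@@H]3C(C)(C)CCC[C@@]23C | intermediate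
5 | ent-8α,16-dihydroxy-14,15-dinorlabdan-13-one (8-OH equatorial, core as in 3) | OCC(=O)CC[C@@H]1[C@@](C)(O)CC[C@@H]2C(C)(C)CCC[C@@]12C | intermediate
6 | tert-butyl ent-8α,16-dihydroxylabd-13E-en-15-oate (CH2OH trans to CO2t-Bu) | OC/C(=C/C(=O)OC(C)(C)C)CC[C@@H]1[C@@](C)(O)CC[C@@H]2C(C)(C)CCC[C@@]12C | intermediate
7 | tert-butyl ent-16-acetoxy-8α-hydroxylabd-13E-en-15-oate | CC(=O)OC/C(=C/C(=O)OC(C)(C)C)CC[C@@H]1[C@@](C)(O)CC[C@@H]2C(C)(C)CCC[C@@]12C | intermediate
8 | 8-chlorosulfite of 7 | CC(=O)OC/C(=C/C(=O)OC(C)(C)C)CC[C@@H]1[C@@](C)(OS(=O)Cl)CC[C@@H]2C(C)(C)CCC[C@@]12C | intermediate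
9 | tert-butyl ent-16-acetoxylabda-8(17),13E-dien-15-oate | CC(=O)OC/C(=C/C(=O)OC(C)(C)C)CC[C@@H]1C(=C)CC[C@@H]2C(C)(C)CCC[C@@]12C | intermediate
10 | tert-butyl ent-16-acetoxy-17-hydroperoxylabda-7,13E-dien-15-oate | CC(=O)OC/C(=C/C(=O)OC(C)(C)C)CC[C@@H]1C(COO)=CC[C@@H]2C(C)(C)CCC[C@@]12C | intermediate
11 | 17-peracetate of 10 | CC(=O)OC/C(=C/C(=O)OC(C)(C)C)CC[C@@H]1C(COOC(C)=O)=CC[C@@H]2C(C)(C)CCC[C@@]12C | intermediate
12 | tert-butyl ent-16-acetoxy-17-oxolabda-7,13E-dien-15-oate | CC(=O)OC/C(=C/C(=O)OC(C)(C)C)CC[C@@H]1C(C=O)=CC[C@@H]2C(C)(C)CCC[C@@]12C | intermediate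
13 | ent-16-acetoxy-17-oxolabda-7,13E-dien-15-oic acid | CC(=O)OC/C(=C/C(=O)O)CC[C@@H]1C(C=O)=CC[C@@H]2C(C)(C)CCC[C@@]12C | intermediate
14 | ent-16-acetoxy-17-oxo-7α-(phenylselanyl)-8βH-labd-13E-en-15-oic acid (SePh axial and anti to CH3-20; CHO equatorial, cis to SePh, trans to the C9 chain) | CC(=O)OC/C(=C/C(=O)O)CC[C@@H]1[C@@H](C=O)[C@@H]([Se]c3ccccc3)C[C@@H]2C(C)(C)CCC[C@@]12C | intermediate
15 | selenoxide of 14 (Se configuration undefined) | CC(=O)OC/C(=C/C(=O)O)CC[C@@H]1[C@@H](C=O)[C@@H]([Se](=O)c3ccccc3)C[C@@H]2C(C)(C)CCC[C@@]12C | intermediate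
16 | (2E)-3-(acetoxymethyl)-5-[(1R,2S,4aR,8aS)-2-formyl-5,5,8a-trimethyl-1,2,4a,5,6,7,8,8a-octahydronaphthalen-1-yl]pent-2-enoic acid; in labdane numbering (5R,8S,9R,10S), 13E | CC(=O)OC/C(=C/C(=O)O)CC[C@@H]1[C@@H](C=O)C=C[C@@H]2C(C)(C)CCC[C@@]12C | target

## Step count

Total steps: 8. Longest linear sequence: 8.

## Steps most likely to fail

**Step 2.** The confined acid is proven only for the lower homologue that closes a γ-lactone, so conversion or ee may drop for the δ-lactone closure. The fallback sets out from 2 and comes back at 3. Compound 2 is cyclised with ClSO3H in 2-nitropropane at −78 °C to racemic ambreinolide F1. This is saponified with KOH to the racemic 8-hydroxy acid F2. The 1-phenylethylammonium salt of the ent-acid F3, formed with the appropriate amine enantiomer, is crystallised to constant rotation. Acidification in warm toluene then frees the amine and recloses the lactone to 3.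

**Step 3.** The dianion may enolise the lactone, or the adduct may collapse early and take up a second equivalent. The fallback sets out from 3 and comes back at 7. The lactone is opened with dimethylsulfoxonium methylide (Me3S(O)I, NaH, THF–DMSO) to the β-keto sulfoxonium ylide F4. An [Ir(cod)Cl]2-catalysed O–H insertion with AcOH gives the 16-acetoxy-13-ketone F5. The same stabilised Wittig ylide then gives 7, which enters step 5 at the SOCl2 stage.

**Step 8.** Enolisation of the β-seleninyl aldehyde could expel the selenium by E1cB and return the conjugated enal. The fallback sets out from 14 and comes back at 16. The aldehyde is masked by reduction with NaBH4 (THF–MeOH, −20 °C) to the 17-alcohol selenide F6. H2O2–pyridine gives the selenoxide F7, which eliminates towards C6 only and forms the homoallylic alcohol F8. NaHCO3-buffered Dess–Martin oxidation gives 16 without conjugation.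

## Further compounds

F1 | step 2 | racemic ambreinolide | O=C1CC[C@@H]2[C@@](C)(O1)CC[C@@H]3C(C)(C)CCC[C@@]23C.O=C1CC[C@H]2[C@](C)(O1)CC[C@H]3C(C)(C)CCC[C@]23C
F2 | step 2 | racemic 8α-hydroxy-14,15,16-trinorlabdan-13-oic acid | OC(=O)CC[C@@H]1[C@@](C)(O)CC[C@@H]2C(C)(C)CCC[C@@]12C.OC(=O)CC[C@H]1[C@](C)(O)CC[C@H]2C(C)(C)CCC[C@]12C
F3 | step 2 | 1-phenylethylammonium salt of ent-8α-hydroxy-14,15,16-trinorlabdan-13-oic acid (one amine enantiomer, drawn without its configuration) | CC([NH3+])c1ccccc1.[O-]C(=O)CC[C@@H]1[C@@](C)(O)CC[C@@H]2C(C)(C)CCC[C@@]12C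
F4 | step 3 | β-keto dimethylsulfoxonium ylide from 3 | C[S+](C)(=O)[CH-]C(=O)CC[C@@H]1[C@@](C)(O)CC[C@@H]2C(C)(C)CCC[C@@]12C
F5 | step 3 | ent-16-acetoxy-8α-hydroxy-14,15-dinorlabdan-13-one | CC(=O)OCC(=O)CC[C@@H]1[C@@](C)(O)CC[C@@H]2C(C)(C)CCC[C@@]12C
F6 | step 8 | ent-16-acetoxy-17-hydroxy-7α-(phenylselanyl)-8βH-labd-13E-en-15-oic acid | CC(=O)OC/C(=C/C(=O)O)CC[C@@H]1[C@@H](CO)[C@@H]([Se]c3ccccc3)C[C@@H]2C(C)(C)CCC[C@@]12C
F7 | step 8 | selenoxide of F6 | CC(=O)OC/C(=C/C(=O)O)CC[C@@H]1[C@@H](CO)[C@@H]([Se](=O)c3ccccc3)C[C@@H]2C(C)(C)CCC[C@@]12C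
F8 | step 8 | ent-16-acetoxy-17-hydroxy-8βH-labda-6,13E-dien-15-oic acid | CC(=O)OC/C(=C/C(=O)O)CC[C@@H]1[C@@H](CO)C=C[C@@H]2C(C)(C)CCC[C@@]12C
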